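**The charge.** The closed vessel starts from electrophile and nucleophile at 0.46 M and 1.15 M, in the amber and ochre runs and in Monday's, Friday's and Saturday's alike; the free base differs.

| flask | electrophile | nucleophile | free base | remark | time |
|---|---|---|---|---|---|
| amber | 0.46 M | 1.15 M | 0.73 M | run made earlier |  |
| ochre | 0.46 M | 1.15 M | 1.7 M | run made earlier |  |
| Monday's | 0.46 M | 1.15 M | 0.510 M |  | 1.0 h |
| Friday's | 0.46 M | 1.15 M | 0.760 M |  | 1.0 h |
| Saturday's | 0.46 M | 1.15 M | 1.10 M |  | 1.0 h |

| run | time / min | electrophile / % | target / % |
|---|---|---|---|
| amber | 3.00 | 26.9 | 64.1 |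
| amber | 10.0 | 6.3 | 66.6 |
| amber | 15.0 | 5.2 | 60.6 |
| amber | 25.0 | 2.2 | 56.8 |
| amber | 40.0 | 0.9 | 50.7 |
| amber | 50.0 | 0.6 | 49.5 |
| amber | 60.0 | 1.4 | 47.0 |
| ochre | 8.00 | 9.9 | 65.7 |
| ochre | 15.0 | 4.9 | 61.5 |
| ochre | 25.0 | 3.7 | 55.0 |
| ochre | 30.0 | 2.6 | 54.1 |
| ochre | 40.0 | 0 | 51.5 |
| ochre | 50.0 | 0.7 | 49.7 |
| ochre | 60.0 | 1.6 | 48.1 |

(readings scatter by 1 percentage point)

- part of the electrophile that has reacted at the end, Monday's
- part of the electrophile that has reacted at the end, Friday's
- part of the electrophile that has reacted at the end, Saturday's
- what raising the concentration of free base from its lowest to its highest value here does to the part of the electrophile that has reacted (changes below 5 percentage points count as none) (no change / it falls / it rises)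



**One number.** Nucleophile charged over electrophile charged, the equivalents 2.50, says how many nucleophiles are charged per electrophile, so the electrophile is the limiting reagent by charge. Amber and ochre share this number, and so do the new flasks.

**The remainder.** In amber and ochre nearly all the electrophile has reacted by the last readings at 60.0 min, which is the asked 1.0 h, so I reckon the small remainder. Amber reads 1.4% and ochre 1.6%, a mean of 1.50%, so I expect 98.5% reacted.

**Is it enough?** Ochre is charged with 2.33 times amber's free base, yet the two remainders differ by 0.2 percentage points, less than the scatter of 1 point. Friday's and Saturday's lie inside that span of free base. Monday's 0.510 M lies below amber's, so there the remainder read from amber and ochre is less tested.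

**The forecast.** It gives 98.3% for Monday's (95.5% to 99.8%), 99% for Friday's, 99% for Saturday's and no change, holding that “base is not in the rate law; it only takes up acid”. My reckoning gives one figure for the three flasks, and the forecast gives these separate ones.

**The result.** Monday's gives 98.9%, Friday's 98.9% and Saturday's 98.9%: no change, with a change of 0.034 points.

    2 free base → self-condensation product (k = 1.73 × 10⁻⁴ M⁻¹ s⁻¹)
    electrophile + nucleophile → acid set free + target (k = 0.0110 M⁻¹ s⁻¹)
    nucleophile + target → over-reaction product (k = 0.00229 M⁻¹ s⁻¹)
    acid set free + free base ⇌ salt of the base (K = 4700 M⁻¹, k = 0.00240 M⁻¹ s⁻¹)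
    acid set free + target → side product (k = 8.54 × 10⁻⁴ M⁻¹ s⁻¹)
    nucleophile + acid set free ⇌ protonated nucleophile, settled at all times (K = 4340 M⁻¹)

At the end of Friday's, 1.90% of the nucleophile is still free, beside 0.440 M of protonated nucleophile; through the equivalents, that free part equals 4.75% of the electrophile charged. Saturday's flask, left until 4.0 h, reaches 99.8% with free nucleophile equal to 2.43% of the electrophile charged.

The numbers in the tables were computed for substances that don't exist, noise included.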